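**Strategy.** Ring A and its γ-lactone bridge are made in one operation from two pieces (gibberellane numbering). The C2–C3–C4(–C18)–C19 unit is the dianion of a 2-methylacetoacetate. The C1–C10(O)–C5 unit is a bis-electrophile: a C10 spiro-epoxide next to the C5=C6–C7 enoate of a preformed ring B/C hydrindane. In the key step C2 opens the epoxide at C1 (C1–C2), the C4 enolate adds to C5 (C4–C5, closing ring A) and the freed C10 alkoxide lactonises onto C19. The step exploits the C3 carbinol flanked by C2 and C4, the oxygen on C10, and C5 being the β-carbon of the C7 carboxyl. Ring D and the C15 hydroxyl follow.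

Key step: step 11

Remark: gibberellane numbering (C1–C19) and the α/β convention of gibberellins are used for all intermediates from 11 on; step 2 is written for the ligand enantiomer that gives (S)-4.

Step 1
Reactants: 1 3-ethoxycyclohex-2-en-1-one; 2 allyl chloroformate
Product: 3 allyl 5-ethoxycyclohexa-1,5-dien-1-yl carbonate
Conditions: LiN(SiMe3)2, TMEDA, THF, −78 °C; then 2
Reagents that add atoms: none
Why: Kinetic deprotonation of the vinylogous ester at its CH2 next to the carbonyl and O-acylation of the cross-conjugated lithium dienolate (enol carbonate formation, favoured by TMEDA) should give the substrate for decarboxylative allylation.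

Step 2
Reactants: 3 allyl 5-ethoxycyclohexa-1,5-dien-1-yl carbonate
Product: 4 (6S)-6-allyl-3-ethoxycyclohex-2-en-1-one
Conditions: Pd2(dba)3·CHCl3 (2.5 mol %), ANDEN-phenyl Trost ligand (5.5 mol %, enantiomer giving the S enone), 1,4-dioxane, 23 °C
Reagents that add atoms: none
Why: In this decarboxylative asymmetric allylic alkylation (Tsuji–Trost type) the π-allylpalladium/enolate ion pair recombines inside the chiral ligand pocket, which should set the tertiary stereocentre (the future C9) under neutral conditions that do not epimerise it.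

Step 3
Reactants: 4 (6S)-6-allyl-3-ethoxycyclohex-2-en-1-one; 5 1-(trimethylsilyl)propyne
Product: 7 (4S)-4-allyl-3-[3-(trimethylsilyl)prop-2-yn-1-yl]cyclohex-2-en-1-one, via carbinol 6 (not isolated)
Conditions: 5, n-BuLi, TMEDA, THF, −20 °C; CeCl3, −78 °C; then 4; then 1 M HCl, 0 → 23 °C
Reagents that add atoms: water, O
Why: This is a Stork–Danheiser transposition, in which 1,2-addition of the propargylic organocerium (cerium suppresses enolisation, the silyl group directs reaction through the CH2 terminus) and acid hydrolysis/dehydration of carbinol 6 move the carbonyl to the future C13 and place the C15–C17 unit on the future C8 without touching the stereocentre.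

Step 4
Reactants: 8 acryloyl chloride; 9 2-(trimethylsilyl)ethanol
Product: 10 2-(trimethylsilyl)ethyl acrylate
Conditions: Et3N, CH2Cl2, 0 °C
Reagents that add atoms: none
Why: Acylation of a primary alcohol by an acid chloride (esterification) gives the cross-metathesis partner that carries the fluoride-labile ester.

Step 5
Reactants: 7 (4S)-4-allyl-3-[3-(trimethylsilyl)prop-2-yn-1-yl]cyclohex-2-en-1-one; 10 2-(trimethylsilyl)ethyl acrylate
Product: 11 2-(trimethylsilyl)ethyl (2E)-4-{(1S)-4-oxo-2-[3-(trimethylsilyl)prop-2-yn-1-yl]cyclohex-2-en-1-yl}but-2-enoate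
Conditions: second-generation Hoveyda–Grubbs catalyst (5 mol %), CH2Cl2, 40 °C
Reagents that add atoms: none
Why: Olefin cross-metathesis of the terminal allyl group with an acrylate should give the (E)-enoate, the trisubstituted enone and the silyl-capped alkyne being inert to the catalyst.

Step 6
Reactants: 11 the dienone ester of step 5
Product: 12 2-(trimethylsilyl)ethyl cis-5-oxo-3a-[3-(trimethylsilyl)prop-2-yn-1-yl]-3a,4,5,6,7,7a-hexahydro-1H-indene-3-carboxylate (rings B and C; C13 ketone; C5=C6 enoate; C8 propargyl cis to H-9)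
Conditions: PMe3 (0.3 equiv), t-AmOH, 23 → 60 °C
Reagents that add atoms: none
Why: In this intramolecular Rauhut–Currier reaction PMe3 adds to C5 of the unhindered enoate, the ester enolate attacks C8 of the β,β-disubstituted enone in a 5-exo-trig Michael addition and loss of PMe3 restores C5=C6, the three-atom tether from C9 forcing the cis ring fusion and so setting the C8 quaternary centre.

Step 7
Reactants: 12 the bicyclic keto enoate
Product: 13 the C13 ethylene ketal (1,3-dioxolane) of 12
Conditions: (Me3SiOCH2)2, Me3SiOTf (5 mol %), CH2Cl2, −78 → −20 °C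
Reagents that add atoms: 1,2-bis(trimethylsilyloxy)ethane, C[Si](C)(C)OCCO[Si](C)(C)C
Why: Noyori acetalisation protects the saturated C13 ketone at low temperature so that only the C10 carbonyl made next is exposed to the carbon nucleophiles of steps 9 and 11.

Step 8
Reactants: 13 the C13 ketal
Product: 14 the C10 ketone of 13 (ring B 4-oxo-2-enoate: C10=O, C5=C6–CO2CH2CH2SiMe3)
Conditions: CrO3, 3,5-dimethylpyrazole, CH2Cl2, −20 °C
Reagents that add atoms: chromium trioxide, O=[Cr](=O)=O
Why: Chromium trioxide–3,5-dimethylpyrazole allylic oxidation should convert the only ring allylic methylene (C10, γ to the ester) into the ketone, as known for cyclopentene-1-carboxylates.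

Step 9
Reactants: 14 the C10 ketone; 15 chloroiodomethane
Product: 17 the C10 spiro-epoxide (C1 on the β face; epoxide oxygen α), via chlorohydrin 16 (not isolated)
Conditions: 15, MeLi·LiBr, THF, −78 → 23 °C
Reagents that add atoms: none
Why: Chloromethyllithium formed in situ by iodine–lithium exchange adds 1,2 to the C10 ketone (carbenoid epoxidation) from the convex β face of the cis-hydrindane, anti to ring C, and the chlorohydrin alkoxide closes to the epoxide, so C1 is β and the oxygen α.

Step 10
Reactants: 18 ethyl 2-methyl-3-oxobutanoate; 9 2-(trimethylsilyl)ethanol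
Product: 19 2-(trimethylsilyl)ethyl 2-methyl-3-oxobutanoate
Conditions: DMAP (0.2 equiv), toluene, 110 °C, removal of EtOH
Reagents that add atoms: none
Why: DMAP-catalysed transesterification of a β-keto ester through its acylketene gives the keto ester whose leaving alkoxide in step 11 matches the C7 ester, so no ester scrambling can occur.

Step 11
Reactants: 17 the C10 spiro-epoxide; 19 2-(trimethylsilyl)ethyl 2-methyl-3-oxobutanoate
Product: 22 the ring A/B/C keto lactone (19,10-γ-lactone; C3 ketone; 18-methyl; H-5β; 6β-CO2CH2CH2SiMe3; C13 dioxolane; C8 CH2C≡CSiMe3), via hydroxy keto ester 20 (not isolated), via Michael adduct 21 (not isolated)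
Conditions: 19, NaH, THF, 0 °C; n-BuLi, 0 °C; then 17, −20 → 23 °C; 45 °C; then 2-(trimethylsilyl)ethanol (1 equiv), 0 → 23 °C; AcOH, 0 °C
Reagents that add atoms: none
Why: The γ-carbon (C2) of the sodium lithium dianion of 19 opens the spiro-epoxide at its unhindered methylene C1 by SN2 attack (Huckin–Weiler dianion alkylation by an epoxide), forming C1–C2 and leaving the C10 alkoxide and the stabilised C4 enolate of 20. The C4 enolate then adds to C5 of the enoate in a reversible 6-exo-trig intramolecular Michael addition that closes ring A and forms C4–C5 (21), and the C10 alkoxide attacks the C19 ester in a 5-exo-trig acyl substitution that closes the γ-lactone and expels 2-(trimethylsilyl)ethoxide; the closest known reaction type is the [3+3] annulation of β-keto ester dianions with 1,3-bis-electrophiles, here ended by lactonisation. C10 is already fixed, and only the Michael adduct in which C4 is bonded to the α face of C5 (cis to the C10 oxygen) with C19 turned towards that oxygen can lactonise, so the reversible Michael step should funnel the C4/C5 diastereomers into 22, the lactone tether setting H-5β and placing the 18-methyl on the face opposite to the bridge. C6 is set last, when the added alcohol protonates the C6 ester enolate and the matching alkoxide/alcohol pair equilibrates this centre to the more stable 6β-ester, trans to C4 and clear of the 18-methyl. The step needs attack at C1 in preference to conjugate addition at C5 or attack on the esters, which the epoxide strain, the quaternary carbons C10 and C8 that flank the enoate and the low temperature of the first stage should secure; the C10 alkoxide cannot reach C7 before the Michael step because C10 and C7 are trans across C5=C6.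

Step 12
Reactants: 22 the keto lactone
Product: 24 the 3β-hydroxy C13 ketone, via hydroxy ketal 23 (not isolated)
Conditions: KBH(s-Bu)3 (K-Selectride), THF, −78 °C; then 2 M HCl, THF, 23 °C
Reagents that add atoms: water, O
Why: The bulky hydride should attack the C3 ketone along the equatorial trajectory from the α face (steric approach control) to give the axial 3β-alcohol, and aqueous acid in the same flask hydrolyses the dioxolane (acetal hydrolysis) to free the C13 ketone.

Step 13
Reactants: 24 the 3β-hydroxy C13 ketone
Product: 25 the terminal alkyne (C8 CH2C≡CH)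
Conditions: AgNO3 (0.2 equiv), acetone–H2O, 23 °C
Reagents that add atoms: none
Why: Silver-catalysed protodesilylation of the alkynylsilane is neutral, so the β-hydroxy lactone (prone to retro-aldol epimerisation in base) and the silylethyl ester survive.

Step 14
Reactants: 25 the terminal alkyne
Product: 26 the 15-deoxy precursor of the target as its 2-(trimethylsilyl)ethyl ester (ring D closed: 3β-hydroxyl; 13-hydroxyl; 16-methylene)
Conditions: SmI2, HMPA, t-BuOH, THF, 0 → 23 °C
Reagents that add atoms: none
Why: In this SmI2-mediated ketyl–alkyne reductive cyclisation the C13 ketyl adds 5-exo-dig to C16 of the axial propargyl group and the vinyl radical is reduced and protonated, giving the bridgehead alcohol and the exocyclic methylene with C13 fixed by the geometry of the bicyclo[3.2.1]octane.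

Step 15
Reactants: 26 the 15-deoxy ester
Product: 27 the 15α-hydroxy (15-epi) 2-(trimethylsilyl)ethyl ester
Conditions: SeO2 (0.5 equiv), t-BuOOH, CH2Cl2, 23 °C
Reagents that add atoms: selenium dioxide, O=[Se]=O; tert-butyl hydroperoxide, CC(C)(C)OO
Why: SeO2 allylic hydroxylation (ene reaction, then [2,3]-sigmatropic shift) can only reach C15 and should deliver oxygen to the exo (α) face of ring D, giving the 15α-alcohol that the next two steps invert.

Step 16
Reactants: 27 the 15α-alcohol
Product: 28 the 15-oxo 2-(trimethylsilyl)ethyl ester (16-methylene-15-ketone)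
Conditions: MnO2, CH2Cl2, 23 °C
Reagents that add atoms: none
Why: MnO2 oxidises only the allylic 15-alcohol, leaving the secondary 3β-alcohol and the tertiary 13-alcohol untouched.

Step 17
Reactants: 28 the 15-ketone
Product: 29 the 2-(trimethylsilyl)ethyl ester of the target (15β-hydroxyl)
Conditions: NaBH4, CeCl3·7H2O, MeOH, −78 °C
Reagents that add atoms: none
Why: In this Luche 1,2-reduction hydride should add to C15 from the exo (α) face of the bicyclo[3.2.1]octane, away from the endo hydrogen on C11, giving the 15β-alcohol without conjugate reduction.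

Step 18
Reactants: 29 the 2-(trimethylsilyl)ethyl ester of the target
Product: 30 the target gibberellin (free C7 acid)
Conditions: Bu4NF, THF, 0 → 23 °C; then dilute HCl to pH 3, 0 °C
Reagents that add atoms: none
Why: Fluoride-induced β-elimination of the 2-(trimethylsilyl)ethyl ester frees the C7 acid without the aqueous base that epimerises C3 of 3β-hydroxy lactones by retro-aldol cleavage.

**Compound list**

1 | 3-ethoxycyclohex-2-en-1-one | CCOC1=CC(=O)CCC1 | starting material
2 | allyl chloroformate | C=CCOC(=O)Cl | starting material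
3 | allyl 5-ethoxycyclohexa-1,5-dien-1-yl carbonate | CCOC1=CC(OC(=O)OCC=C)=CCC1 | intermediate
4 | (6S)-6-allyl-3-ethoxycyclohex-2-en-1-one | C=CC[C@@H]1CCC(OCC)=CC1=O | intermediate
5 | 1-(trimethylsilyl)propyne | CC#C[Si](C)(C)C | starting material
6 | (6S)-6-allyl-3-ethoxy-1-[3-(trimethylsilyl)prop-2-yn-1-yl]cyclohex-2-en-1-ol (carbinol, both C1 epimers) | C=CC[C@@H]1CCC(OCC)=CC1(O)CC#C[Si](C)(C)C | intermediate
7 | (4S)-4-allyl-3-[3-(trimethylsilyl)prop-2-yn-1-yl]cyclohex-2-en-1-one | C[Si](C)(C)C#CCC1=CC(=O)CC[C@H]1CC=C | intermediate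
8 | acryloyl chloride | C=CC(=O)Cl | starting material
9 | 2-(trimethylsilyl)ethanol | OCC[Si](C)(C)C | starting material
10 | 2-(trimethylsilyl)ethyl acrylate | C=CC(=O)OCC[Si](C)(C)C | intermediate
11 | 2-(trimethylsilyl)ethyl (2E)-4-{(1S)-4-oxo-2-[3-(trimethylsilyl)prop-2-yn-1-yl]cyclohex-2-en-1-yl}but-2-enoate | C[Si](C)(C)C#CCC1=CC(=O)CC[C@H]1C/C=C/C(=O)OCC[Si](C)(C)C | intermediate
12 | cis-fused ring B/C keto enoate (C13 ketone, C5=C6 enoate, C8 propargyl cis to H-9) | C[Si](C)(C)C#CC[C@]23CC(=O)CC[C@H]2CC=C3C(=O)OCC[Si](C)(C)C | intermediate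
13 | C13 ethylene ketal of 12 | C[Si](C)(C)C#CC[C@]23CC4(OCCO4)CC[C@H]2CC=C3C(=O)OCC[Si](C)(C)C | intermediate
14 | C10 ketone of 13 (ring B 4-oxo-2-enoate) | C[Si](C)(C)C#CC[C@]23CC4(OCCO4)CC[C@H]2C(=O)C=C3C(=O)OCC[Si](C)(C)C | intermediate
15 | chloroiodomethane | ClCI | starting material
16 | chlorohydrin (C10 α-hydroxyl, β-chloromethyl C1) | C[Si](C)(C)C#CC[C@]23CC4(OCCO4)CC[C@H]2[C@](O)(CCl)C=C3C(=O)OCC[Si](C)(C)C | intermediate
17 | C10 spiro-epoxide (C1 β, oxygen α) | C[Si](C)(C)C#CC[C@]23CC4(OCCO4)CC[C@H]2[C@]5(CO5)C=C3C(=O)OCC[Si](C)(C)C | intermediate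
18 | ethyl 2-methyl-3-oxobutanoate | CCOC(=O)C(C)C(C)=O | starting material
19 | 2-(trimethylsilyl)ethyl 2-methyl-3-oxobutanoate | CC(=O)C(C)C(=O)OCC[Si](C)(C)C | intermediate
20 | hydroxy keto ester (C1–C2 formed, C10 α-hydroxyl, C4 epimers) | C[Si](C)(C)C#CC[C@]23CC4(OCCO4)CC[C@H]2[C@](O)(CCC(=O)C(C)C(=O)OCC[Si](C)(C)C)C=C3C(=O)OCC[Si](C)(C)C | intermediate
21 | Michael adduct (ring A closed, C10 hydroxyl and C19 ester cis, not yet lactonised) | C[Si](C)(C)C#CC[C@]23CC4(OCCO4)CC[C@H]2[C@]1(O)CCC(=O)[C@@](C)(C(=O)OCC[Si](C)(C)C)[C@H]1[C@@H]3C(=O)OCC[Si](C)(C)C | intermediate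
22 | ring A/B/C keto lactone (3-oxo, 19,10-lactone, C13 dioxolane, C8 CH2C≡CSiMe3) | C[Si](C)(C)C#CC[C@]23CC4(OCCO4)CC[C@H]2[C@@]12CCC(=O)[C@@](C)(C(=O)O1)[C@H]2[C@@H]3C(=O)OCC[Si](C)(C)C | intermediate
23 | 3β-hydroxy ketal | C[Si](C)(C)C#CC[C@]23CC4(OCCO4)CC[C@H]2[C@@]12CC[C@H](O)[C@@](C)(C(=O)O1)[C@H]2[C@@H]3C(=O)OCC[Si](C)(C)C | intermediate
24 | 3β-hydroxy C13 ketone | C[Si](C)(C)C#CC[C@]23CC(=O)CC[C@H]2[C@@]12CC[C@H](O)[C@@](C)(C(=O)O1)[C@H]2[C@@H]3C(=O)OCC[Si](C)(C)C | intermediate
25 | 3β-hydroxy C13 ketone with terminal alkyne | C#CC[C@]23CC(=O)CC[C@H]2[C@@]12CC[C@H](O)[C@@](C)(C(=O)O1)[C@H]2[C@@H]3C(=O)OCC[Si](C)(C)C | intermediate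
26 | 15-deoxy precursor of the target as 2-(trimethylsilyl)ethyl ester (3β,13-dihydroxy-16-methylene 19,10-lactone 7-ester) | C=C1C[C@]23C[C@@]1(O)CC[C@H]2[C@@]12CC[C@H](O)[C@@](C)(C(=O)O1)[C@H]2[C@@H]3C(=O)OCC[Si](C)(C)C | intermediate
27 | 15α-hydroxy (15-epi) 2-(trimethylsilyl)ethyl ester (3β,13,15α-trihydroxy-16-methylene 19,10-lactone 7-ester) | C=C1[C@H](O)[C@]23C[C@@]1(O)CC[C@H]2[C@@]12CC[C@H](O)[C@@](C)(C(=O)O1)[C@H]2[C@@H]3C(=O)OCC[Si](C)(C)C | intermediate
28 | 15-oxo 2-(trimethylsilyl)ethyl ester (3β,13-dihydroxy-16-methylene-15-oxo 19,10-lactone 7-ester) | C=C1C(=O)[C@]23C[C@@]1(O)CC[C@H]2[C@@]12CC[C@H](O)[C@@](C)(C(=O)O1)[C@H]2[C@@H]3C(=O)OCC[Si](C)(C)C | intermediate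
29 | 2-(trimethylsilyl)ethyl ester of the target (3β,13,15β-trihydroxy-16-methylene 19,10-lactone 7-ester) | C=C1[C@@H](O)[C@]23C[C@@]1(O)CC[C@H]2[C@@]12CC[C@H](O)[C@@](C)(C(=O)O1)[C@H]2[C@@H]3C(=O)OCC[Si](C)(C)C | intermediate
30 | the target gibberellin (3β,13,15β-trihydroxy-16-methylene 19,10-lactone 7-carboxylic acid) | C=C1[C@@H](O)[C@]23C[C@@]1(O)CC[C@H]2[C@@]12CC[C@H](O)[C@@](C)(C(=O)O1)[C@H]2[C@@H]3C(=O)O | target

**Step count.** Total: 18 steps. Longest linear sequence: 16 steps (1–3, 5–9, 11–18); steps 4 and 10 make the two ester reagents.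

**Steps most likely to fail, with fallbacks**

Step 11 (key step). The dianion may add in conjugate fashion to C5 or to an ester instead of opening the epoxide. The Michael/lactonisation funnel may stall at a cis-fused Michael adduct that cannot lactonise. The liberated alkoxide may open the β-keto lactone by retro-Claisen attack at C3. The fallback makes the lactone before the Michael addition, in separate known steps and without free alkoxide. It sets out from 17: the dianion of 19 opens the epoxide under BF3·OEt2 at −78 °C and hydroxy keto ester 20 is isolated. Heating 20 in toluene at 110 °C expels 9 to give an acylketene that the tertiary C10 hydroxyl traps, giving the seven-membered keto lactone F1. DBU in MeCN then adds C4 across the ring to C5 (5-exo-trig, cis to the lactone oxygen by necessity), and the route is rejoined at 22.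

Step 6. The phosphine may fail to trigger attack of the ester enolate on the hindered β,β-disubstituted enone, or the basic zwitterion may racemise the γ-stereocentre of 11 before cyclisation. The fallback forms the C6–C8 bond by a vinyl radical instead and sets out from 7, bypassing steps 5 and 6. Ozonolysis (ozone, then Me2S) of the terminal alkene gives the aldehyde F2, and CBr4/PPh3 (Corey–Fuchs olefination) gives the 1,1-dibromoalkene F3. Bu3SnH/AIBN generates the α-bromovinyl radical, which cyclises 5-exo onto C8 of the enone to give the cis-fused bicyclic vinyl bromide F4. Alkoxycarbonylation (Pd(OAc)2, dppf, CO, 9, Et3N) returns to the route at 12.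

Step 8. Oxidation may also occur at the propargylic C15 methylene, or the allylic oxidation may stop short of the ketone or over-oxidise. The fallback brings in the C10 oxygen through an epoxide and sets out from 13. LiN(i-Pr)2/HMPA at −78 °C followed by kinetic protonation with AcOH deconjugates the ester to the β,γ-unsaturated ester F5 (C5=C10). mCPBA gives the epoxy ester F6 (the silyl alkyne is inert), and DBU opens it by E1cB elimination to the γ-hydroxy enoate F7. MnO2 oxidation of this allylic alcohol returns to the route at 14.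

**Further compounds**

F1 | step 11 | seven-membered keto lactone (C10–O–C19 closed, C4–C5 open) | C[Si](C)(C)C#CC[C@]23CC4(OCCO4)CC[C@H]2[C@]5(CCC(=O)C(C)C(=O)O5)C=C3C(=O)OCC[Si](C)(C)C
F2 | step 6 | 2-{(1S)-4-oxo-2-[3-(trimethylsilyl)prop-2-yn-1-yl]cyclohex-2-en-1-yl}acetaldehyde | C[Si](C)(C)C#CCC1=CC(=O)CC[C@H]1CC=O
F3 | step 6 | (4S)-4-(3,3-dibromoallyl)-3-[3-(trimethylsilyl)prop-2-yn-1-yl]cyclohex-2-en-1-one | C[Si](C)(C)C#CCC1=CC(=O)CC[C@H]1CC=C(Br)Br
F4 | step 6 | cis-fused bicyclic vinyl bromide (C6 bromide, C13 ketone) | C[Si](C)(C)C#CC[C@]23CC(=O)CC[C@H]2CC=C3Br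
F5 | step 8 | deconjugated β,γ-unsaturated ester (C5=C10) | C[Si](C)(C)C#CC[C@]23CC4(OCCO4)CC[C@H]2C=CC3C(=O)OCC[Si](C)(C)C
F6 | step 8 | C5,C10-epoxy ester | C[Si](C)(C)C#CC[C@]23CC4(OCCO4)CC[C@H]2C5OC5C3C(=O)OCC[Si](C)(C)C
F7 | step 8 | γ-hydroxy enoate (C10 hydroxyl) | C[Si](C)(C)C#CC[C@]23CC4(OCCO4)CC[C@H]2C(O)C=C3C(=O)OCC[Si](C)(C)C
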